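The leftover counted here is the charge of starting material minus the target read, which measures how far a flask has got towards target: at 34 h, Tuesday's run has 0.172 M of its 0.400 M not read as target. The natural logarithm of charge over that leftover is called the reach here, and Sunday's run can be built up on it one process at a time.

| flask | starting material | reagent | free catalyst | time |
|---|---|---|---|---|
| Tuesday's | 0.400 M | 0.480 M | 0.00400 M |  |
| Monday's | 0.240 M | 0.320 M | 0.00400 M |  |
| Thursday's | 0.400 M | 0.480 M | 0.00800 M |  |
| Friday's | 0.800 M | 0.480 M | 0.00400 M |  |
| Sunday's | 1.00 M | 1.20 M | 0.00400 M | 34 h |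

| run | time / h | [target] / M |
|---|---|---|
| Tuesday's run | 1.9 | 0.0288 |
| Tuesday's run | 5.9 | 0.0810 |
| Tuesday's run | 11 | 0.1328 |
| Tuesday's run | 18 | 0.1790 |
| Tuesday's run | 25 | 0.2084 |
| Tuesday's run | 34 | 0.2284 |
| Monday's run | 1.9 | 0.0170 |
| Monday's run | 5.9 | 0.0481 |
| Monday's run | 11 | 0.0751 |
| Monday's run | 18 | 0.0963 |
| Monday's run | 25 | 0.1170 |
| Monday's run | 34 | 0.1223 |
| Thursday's run | 1.9 | 0.0632 |
| Thursday's run | 5.9 | 0.1423 |
| Thursday's run | 11 | 0.2093 |
| Thursday's run | 18 | 0.2503 |
| Thursday's run | 25 | 0.2662 |
| Thursday's run | 34 | 0.2721 |
| Friday's run | 1.9 | 0.0615 |
| Friday's run | 5.9 | 0.1623 |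
| Friday's run | 11 | 0.2565 |
| Friday's run | 18 | 0.3290 |
| Friday's run | 25 | 0.3582 |
| Friday's run | 34 | 0.3532 |

(scatter of a reading: 0.002 M)

1. the exponent of [starting material] in the starting rate at the charge of the Tuesday's run (at the point where two percent of the starting material have become target) (one fixed amount of target, the same in the runs compared)
2. the exponent of [reagent] in the starting rate at the charge of the Tuesday's run (at the point where two percent of the starting material have become target)
3. target in the Sunday's run at 34 h, as a share of the starting material charged

- Overall: starting material + reagent -> target, with free catalyst as catalyst.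
- Constant volume, constant temperature.
- What is held in complexes is read along with the free species.
- An order is taken over about fifteen percent of the charge, up and down.

The first readings give the orders. Friday's run doubles Tuesday's starting material at equal reagent and gives an order of 1.09. Monday's run, with that order taken as 1, leaves 0.0403 for reagent, a loose figure since the scatter is 0.002 M on a reading of 0.0170 M.

So the main step alone is pseudo-first-order in starting material. Tuesday's first reading gives 0.0379 h⁻¹ per unit of starting material, and Sunday's run has the same free catalyst, 0.00400 M. Held steady, that gives a reach of 1.29 at 34 h, or 72.4% for Sunday's run.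

Next comes the fading. Tuesday's run reads a reach of only 0.846, less than that steady figure, and this reach would put Sunday's run at 57.1%.

Last comes the reagent. Monday's run reaches 0.712, less than Tuesday's, and its reagent charge minus target at 34 h is 0.198 M against 0.252 M in Tuesday's run. The rule carried forward is the loss product, lost reach times reagent charge minus target at 34 h: Tuesday's run gives 0.111 M and Monday's 0.114 M, while Friday's gives a rougher 0.0895 M.

Putting 57.1% into Sunday's run makes reagent charge minus target 0.629 M and gives 67.1%. Going round once more makes it 0.529 M and gives 66.0%, the figure this reckoning commits to.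

The forecast, on the grounds that “reagent is near zero order, probably saturating the catalyst”, gave orders of 1 and 0.08 and a lower 62% for Sunday's run, within 50% to 74%.

The flask gives orders of 1.0 in starting material and 0.15 in reagent, and 63.5% for Sunday's run.

    free catalyst + reagent ⇌ catalyst-reagent complex, settled at all times (12.60 M⁻¹)
    catalyst-reagent complex + starting material → target + free catalyst (12.35 M⁻¹ h⁻¹)
    target → decomposed product (0.008712 h⁻¹)
    2 free catalyst → 2 spent catalyst (35.10 M⁻¹ h⁻¹)

Early in Tuesday's run the apparent order in [free catalyst] is 1.0. At 63.5%, Sunday's run has a reach of 1.01 and a lost reach of 0.281, with 0.565 M of reagent charge minus target. Its loss product is therefore 0.159 M, larger than the 0.111 M carried from Tuesday's run.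

The readings were computed from invented constants, noise included.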